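**Plan**

1. Numbering: each quinone ring is counted C1(=O), C2(OH), C3(Me), C4(=O), C5 (biaryl carbon), C6 (chain carbon); ring A bears the 2-methoxyphenethyl chain, ring B (primed) the phenethyl chain.
2. Retrosynthesis: both hydroxyquinones are unmasked last, ring A from a C4 phenol with a C2 silyl ether and a free C1-H, ring B from a 1',2',4'-trimethoxyarene; ring A is then cut at C1-C6, C3-C4, C1-C2 and C4-C5.
3. Enabling feature: C2(O)-C3(Me) of ring A is a 1-siloxypropyne, and C4, C1, C6, C5 are a vinylketene released from diazo enone 17, in which C5 already carries ring B.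
4. 17 is cut at the diazo carbon (diazo transfer onto methyl ketone 15) and at C5=C6 (Horner-Wadsworth-Emmons between ring B aldehyde 9 and phosphonate 12); 9 is derived from 2,4-dimethoxy-3-methylbenzaldehyde.
5. Forward: ring B is bought as a benzene and decorated (steps 1-6), the chain is joined (steps 7-11), ring A is the only ring built (step 13), and the two quinones are released in steps 14-16.
6. Stereochemistry: the target has no stereocentre; only the E geometry of the enone (step 8) matters, and the hindered biaryl axis forms without control.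

Key step: step 13

Remark: the target SMILES carries no stereodescriptor, so the biaryl axis is treated as unspecified (racemic); 2,4-dimethoxy-3-methylbenzaldehyde (the formylation product of 2,6-dimethoxytoluene) and 1-propynyllithium are taken as purchasable.

**Route**

Step 1
Reactants: 1 2,4-dimethoxy-3-methylbenzaldehyde
Product: 3 2,4-dimethoxy-3-methylphenol, via aryl formate 2 (not isolated)
Conditions: mCPBA, CH2Cl2, 0 °C to rt; then K2CO3 (cat.), MeOH, rt
Reagents that add atoms: 3-chloroperoxybenzoic acid, OOC(=O)c1cccc(Cl)c1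
Why: Baeyer-Villiger (Dakin-type) oxidation of an electron-rich benzaldehyde, in which the ortho/para-methoxylated aryl group migrates and the resulting formate is removed by methanolysis.

Step 2
Reactants: 3 2,4-dimethoxy-3-methylphenol
Product: 4 2-hydroxy-3,5-dimethoxy-4-methylbenzaldehyde
Conditions: MgCl2, Et3N, (CH2O)n, MeCN, reflux; aq. HCl work-up
Reagents that add atoms: paraformaldehyde (as formaldehyde), C=O
Why: Magnesium phenoxide-directed ortho-formylation (Casnati-Skattebøl) delivers formaldehyde only next to the phenol oxygen, and the single free ortho position is the future C6'.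

Step 3
Reactants: 4 2-hydroxy-3,5-dimethoxy-4-methylbenzaldehyde
Product: 5 2,3,5-trimethoxy-4-methylbenzaldehyde
Conditions: MeI, K2CO3, DMF, rt
Reagents that add atoms: iodomethane, CI
Why: Williamson O-methylation of the chelated ortho-hydroxybenzaldehyde, as routinely done for o-vanillin-type phenols.

Step 4
Reactants: 5 2,3,5-trimethoxy-4-methylbenzaldehyde; 6 diethyl benzylphosphonate
Product: 7 (E)-2,3,5-trimethoxy-4-methylstilbene
Conditions: KOtBu, THF, 0 °C to rt
Reagents that add atoms: none
Why: Horner-Wadsworth-Emmons olefination with a benzylphosphonate is the standard stilbene synthesis and gives the E alkene, whose geometry is erased in the next step.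

Step 5
Reactants: 7 (E)-2,3,5-trimethoxy-4-methylstilbene
Product: 8 2,3,5-trimethoxy-4-methyl-1-(2-phenylethyl)benzene
Conditions: H2 (1 atm), 10% Pd/C, EtOAc, rt
Reagents that add atoms: none
Why: Heterogeneous catalytic hydrogenation saturates the stilbene double bond and leaves the aryl methyl ethers untouched.

Step 6
Reactants: 8 2,3,5-trimethoxy-4-methyl-1-(2-phenylethyl)benzene
Product: 9 2,4,5-trimethoxy-3-methyl-6-(2-phenylethyl)benzaldehyde (ring B aldehyde)
Conditions: Cl2CHOMe, TiCl4, CH2Cl2, -78 to 0 °C; then H2O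
Reagents that add atoms: dichloromethyl methyl ether, COC(Cl)Cl; water, O
Why: Rieche formylation attacks the only free position of the trimethoxy ring (C5'), which is ortho to the C4' methoxy and para to the C2' methoxy group, while the unactivated pendant phenyl ring does not compete.

Step 7
Reactants: 10 triethyl phosphonoacetate; 11 1-(2-bromoethyl)-2-methoxybenzene
Product: 12 ethyl 2-(diethoxyphosphoryl)-4-(2-methoxyphenyl)butanoate (racemic)
Conditions: NaH, DMF, 0 to 50 °C
Reagents that add atoms: none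
Why: C-alkylation of the soft, weakly basic phosphonoacetate anion with a primary bromide, which keeps E2 elimination to 2-methoxystyrene in the background.

Step 8
Reactants: 12 ethyl 2-(diethoxyphosphoryl)-4-(2-methoxyphenyl)butanoate; 9 ring B aldehyde
Product: 13 ethyl (2E)-2-[2-(2-methoxyphenyl)ethyl]-3-[2,4,5-trimethoxy-3-methyl-6-(2-phenylethyl)phenyl]prop-2-enoate
Conditions: NaH, THF, 0 °C to reflux
Reagents that add atoms: none
Why: Horner-Wadsworth-Emmons olefination of an aromatic aldehyde with an alpha-alkyl phosphonoacetate, where reversible addition under sodium counter-ion and heat should favour the E alkene with ring B trans to the ester.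

Step 9
Reactants: 13 the E ester
Product: 14 (2E)-2-[2-(2-methoxyphenyl)ethyl]-3-[2,4,5-trimethoxy-3-methyl-6-(2-phenylethyl)phenyl]prop-2-enoic acid
Conditions: LiOH, THF/MeOH/H2O, 60 °C; then aq. HCl
Reagents that add atoms: lithium hydroxide, [Li+].[OH-]
Why: Ordinary saponification of a conjugated ethyl ester with no base-sensitive group elsewhere in the molecule.

Step 10
Reactants: 14 the E acid
Product: 15 (3E)-3-[2-(2-methoxyphenyl)ethyl]-4-[2,4,5-trimethoxy-3-methyl-6-(2-phenylethyl)phenyl]but-3-en-2-one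
Conditions: MeLi (2.5 equiv), THF, -78 to 0 °C; inverse quench into cold aq. HCl
Reagents that add atoms: methyllithium, [Li]C
Why: 1,2-Addition of methyllithium to the lithium carboxylate stops at the dilithium gem-diolate, which releases the methyl ketone only on quench, the classical acid-to-methyl-ketone conversion.

Step 11
Reactants: 15 the E methyl ketone
Product: 17 (3E)-1-diazo-3-[2-(2-methoxyphenyl)ethyl]-4-[2,4,5-trimethoxy-3-methyl-6-(2-phenylethyl)phenyl]but-3-en-2-one, via trifluoroacetyl diketone 16 (not isolated)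
Conditions: LiN(SiMe3)2, THF, -78 °C; CF3CO2CH2CF3; aq. HCl work-up; then MeSO2N3, Et3N, H2O (1 equiv), MeCN, rt
Reagents that add atoms: methanesulfonyl azide, CS(=O)(=O)N=[N+]=[N-]
Why: Detrifluoroacetylative diazo transfer, the method made for alpha'-diazo enones: the kinetic methyl enolate is trifluoroacetylated, and the sulfonyl azide then transfers N2 with loss of the activating group, avoiding the pyrazoline formation that diazomethane risks with an enoyl chloride.

Step 12
Reactants: 18 1-propynyllithium (CH3C≡CLi)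
Product: 20 1-(triisopropylsiloxy)propyne, via lithium ynolate 19 (not isolated)
Conditions: t-BuOOH (anhydrous), LiN(SiMe3)2, THF, -78 °C; add 18, -78 to 0 °C; then iPr3SiOSO2CF3, -78 to 0 °C
Reagents that add atoms: tert-butyl hydroperoxide, CC(C)(C)OO; triisopropylsilyl trifluoromethanesulfonate, CC(C)[Si](C(C)C)(C(C)C)OS(=O)(=O)C(F)(F)F
Why: Oxidation of a lithium acetylide by lithium tert-butyl peroxide gives the ynolate, which the bulky silyl triflate traps on oxygen, the established preparation of 1-siloxyalkynes from terminal alkynes.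

Step 13
Reactants: 17 the diazo enone; 20 1-(triisopropylsiloxy)propyne
Product: 25 3-[2-(2-methoxyphenyl)ethyl]-6-methyl-2-[2,4,5-trimethoxy-3-methyl-6-(2-phenylethyl)phenyl]-5-(triisopropylsiloxy)phenol, via vinylketene 21 (not isolated), via cyclobutenone 22 (not isolated), via dienylketene 23 (not isolated), via cyclohexadienone 24 (not isolated)
Conditions: 20 (2 equiv), hν (254 nm, low-pressure Hg lamp, quartz), ClCH2CH2Cl, rt; then 80 °C
Reagents that add atoms: none
Why: Photochemical Wolff rearrangement of 17 moves the alkenyl carbon C6 from the carbonyl carbon (the future C4) to the diazo carbon C1 and gives vinylketene 21, to which the siloxyalkyne adds in a [2+2] that forms C3-C4 and C1-C2 (cyclobutenone 22). Four-electron conrotatory opening of 22 breaks C4-C1 to dienylketene 23, and six-electron disrotatory electrocyclisation joins ketene carbon C4 to C5; tautomerisation of dienone 24 then closes ring A as the phenol. The closest known reaction is the photochemical diazoketone version of the Danheiser benzannulation with siloxyalkynes, which gives resorcinol monosilyl ethers. No stereocentre is created and the biaryl axis arises racemic. The selectivity required is the orientation of the [2+2]: the ynol ether polarisation makes the methyl-bearing alkyne carbon the nucleophile, so it bonds to the electrophilic ketene carbonyl carbon C4 and places oxygen on C2 and methyl on C3. The E enone geometry keeps ring B on the outside of the triene terminus C5, and the two ortho substituents of ring B block closure onto that ring, so only the C4-C5 bond can form.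

Step 14
Reactants: 25 the ring A phenol
Product: 26 6-[2-(2-methoxyphenyl)ethyl]-3-methyl-5-[2,4,5-trimethoxy-3-methyl-6-(2-phenylethyl)phenyl]-2-(triisopropylsiloxy)-1,4-benzoquinone
Conditions: ON(SO3K)2 (3 equiv), KH2PO4, n-Bu4NHSO4 (cat.), CH2Cl2/H2O, rt
Reagents that add atoms: potassium nitrosodisulfonate, [K+].[K+].[O]N(S(=O)(=O)[O-])S(=O)(=O)[O-]
Why: Teuber oxidation, in which the nitroxyl radical abstracts the phenolic hydrogen, a second one couples at the free para carbon C1 and loss of HN(SO3K)2 gives the para-quinone; both ortho positions are blocked, so no ortho-quinone can form.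

Step 15
Reactants: 26 the ring A siloxyquinone
Product: 27 2-(triisopropylsiloxy)-3-methyl-6-[2-(2-methoxyphenyl)ethyl]-5-[4-methoxy-5-methyl-3,6-dioxo-2-(2-phenylethyl)cyclohexa-1,4-dien-1-yl]-1,4-benzoquinone
Conditions: (NH4)2Ce(NO3)6 (2.5 equiv), MeCN/H2O, 0 °C, short reaction time
Reagents that add atoms: water, O
Why: Oxidative demethylation of the para-dimethoxy pair C1'/C4' by tetravalent cerium gives the para-quinone and keeps the C2' methoxy group; the 1,2,4-trimethoxy ring is far easier to oxidise than the mono-methoxy phenyl ring, which should survive at 0 °C.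

Step 16
Reactants: 27 the bisquinone silyl/methyl ether
Product: 28 2-hydroxy-5-[4-hydroxy-5-methyl-3,6-dioxo-2-(2-phenylethyl)cyclohexa-1,4-dien-1-yl]-6-[2-(2-methoxyphenyl)ethyl]-3-methyl-1,4-benzoquinone (target)
Conditions: aq. NaOH, THF, 0 °C to rt, under argon; then aq. HCl
Reagents that add atoms: sodium hydroxide, [Na+].[OH-]
Why: Both masked enols are vinylogous esters: hydroxide cleaves the silyl one at silicon and replaces the ring B methoxy group by addition-elimination, while the anisole ether is inert, and acidification of the dianion gives the bis(hydroxyquinone).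

**Compound list**

1 | 2,4-dimethoxy-3-methylbenzaldehyde | COc1ccc(C=O)c(OC)c1C | starting material
2 | 2,4-dimethoxy-3-methylphenyl formate | COc1ccc(OC=O)c(OC)c1C | intermediate
3 | 2,4-dimethoxy-3-methylphenol | COc1ccc(O)c(OC)c1C | intermediate
4 | 2-hydroxy-3,5-dimethoxy-4-methylbenzaldehyde | COc1cc(C=O)c(O)c(OC)c1C | intermediate
5 | 2,3,5-trimethoxy-4-methylbenzaldehyde | COc1cc(C=O)c(OC)c(OC)c1C | intermediate
6 | diethyl benzylphosphonate | CCOP(=O)(Cc1ccccc1)OCC | starting material
7 | (E)-2,3,5-trimethoxy-4-methylstilbene | COc1cc(/C=C/c2ccccc2)c(OC)c(OC)c1C | intermediate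
8 | 2,3,5-trimethoxy-4-methyl-1-(2-phenylethyl)benzene | COc1cc(CCc2ccccc2)c(OC)c(OC)c1C | intermediate
9 | 2,4,5-trimethoxy-3-methyl-6-(2-phenylethyl)benzaldehyde (ring B aldehyde) | O=Cc1c(OC)c(C)c(OC)c(OC)c1CCc1ccccc1 | intermediate
10 | triethyl phosphonoacetate | CCOC(=O)CP(=O)(OCC)OCC | starting material
11 | 1-(2-bromoethyl)-2-methoxybenzene | COc1ccccc1CCBr | starting material
12 | ethyl 2-(diethoxyphosphoryl)-4-(2-methoxyphenyl)butanoate (racemic) | CCOC(=O)C(CCc1ccccc1OC)P(=O)(OCC)OCC | intermediate
13 | ethyl (2E)-2-[2-(2-methoxyphenyl)ethyl]-3-[2,4,5-trimethoxy-3-methyl-6-(2-phenylethyl)phenyl]prop-2-enoate | CCOC(=O)/C(CCc1ccccc1OC)=C/c1c(OC)c(C)c(OC)c(OC)c1CCc1ccccc1 | intermediate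
14 | (2E)-2-[2-(2-methoxyphenyl)ethyl]-3-[2,4,5-trimethoxy-3-methyl-6-(2-phenylethyl)phenyl]prop-2-enoic acid | OC(=O)/C(CCc1ccccc1OC)=C/c1c(OC)c(C)c(OC)c(OC)c1CCc1ccccc1 | intermediate
15 | (3E)-3-[2-(2-methoxyphenyl)ethyl]-4-[2,4,5-trimethoxy-3-methyl-6-(2-phenylethyl)phenyl]but-3-en-2-one | CC(=O)/C(CCc1ccccc1OC)=C/c1c(OC)c(C)c(OC)c(OC)c1CCc1ccccc1 | intermediate
16 | (5E)-1,1,1-trifluoro-5-[2-(2-methoxyphenyl)ethyl]-6-[2,4,5-trimethoxy-3-methyl-6-(2-phenylethyl)phenyl]hex-5-ene-2,4-dione | O=C(CC(=O)C(F)(F)F)/C(CCc1ccccc1OC)=C/c1c(OC)c(C)c(OC)c(OC)c1CCc1ccccc1 | intermediate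
17 | (3E)-1-diazo-3-[2-(2-methoxyphenyl)ethyl]-4-[2,4,5-trimethoxy-3-methyl-6-(2-phenylethyl)phenyl]but-3-en-2-one | [N-]=[N+]=CC(=O)/C(CCc1ccccc1OC)=C/c1c(OC)c(C)c(OC)c(OC)c1CCc1ccccc1 | intermediate
18 | 1-propynyllithium | [Li]C#CC | starting material
19 | lithium prop-1-yn-1-olate | CC#C[O-].[Li+] | intermediate
20 | 1-(triisopropylsiloxy)propyne | CC#CO[Si](C(C)C)(C(C)C)C(C)C | intermediate
21 | (3E)-3-[2-(2-methoxyphenyl)ethyl]-4-[2,4,5-trimethoxy-3-methyl-6-(2-phenylethyl)phenyl]buta-1,3-dien-1-one (vinylketene) | O=C=C/C(CCc1ccccc1OC)=C/c1c(OC)c(C)c(OC)c(OC)c1CCc1ccccc1 | intermediate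
22 | 2-methyl-3-(triisopropylsiloxy)-4-[(E)-alkenyl]cyclobut-2-en-1-one, the alkenyl group being C6(2-methoxyphenethyl)=C5H(ring B aryl) (racemic) | O=C1C(C)=C(O[Si](C(C)C)(C(C)C)C(C)C)C1/C(CCc1ccccc1OC)=C/c1c(OC)c(C)c(OC)c(OC)c1CCc1ccccc1 | intermediate
23 | dienylketene C4(=O)=C3(Me)-C2(OSi)=C1H-C6(chain)=C5H(ring B aryl), with C3 and C6 cis across C2=C1 and C1 trans to ring B across C6=C5 | O=C=C(C)/C(O[Si](C(C)C)(C(C)C)C(C)C)=C\C(CCc1ccccc1OC)=C\c1c(OC)c(C)c(OC)c(OC)c1CCc1ccccc1 | intermediate
24 | 5-[2-(2-methoxyphenyl)ethyl]-2-methyl-6-[2,4,5-trimethoxy-3-methyl-6-(2-phenylethyl)phenyl]-3-(triisopropylsiloxy)cyclohexa-2,4-dien-1-one (racemic) | O=C1C(C)=C(O[Si](C(C)C)(C(C)C)C(C)C)C=C(CCc2ccccc2OC)C1c1c(OC)c(C)c(OC)c(OC)c1CCc1ccccc1 | intermediate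
25 | 3-[2-(2-methoxyphenyl)ethyl]-6-methyl-2-[2,4,5-trimethoxy-3-methyl-6-(2-phenylethyl)phenyl]-5-(triisopropylsiloxy)phenol (racemic axis) | Cc1c(O)c(-c2c(OC)c(C)c(OC)c(OC)c2CCc2ccccc2)c(CCc2ccccc2OC)cc1O[Si](C(C)C)(C(C)C)C(C)C | intermediate
26 | 6-[2-(2-methoxyphenyl)ethyl]-3-methyl-5-[2,4,5-trimethoxy-3-methyl-6-(2-phenylethyl)phenyl]-2-(triisopropylsiloxy)-1,4-benzoquinone | CC1=C(O[Si](C(C)C)(C(C)C)C(C)C)C(=O)C(CCc2ccccc2OC)=C(c2c(OC)c(C)c(OC)c(OC)c2CCc2ccccc2)C1=O | intermediate
27 | 2-(triisopropylsiloxy)-3-methyl-6-[2-(2-methoxyphenyl)ethyl]-5-[4-methoxy-5-methyl-3,6-dioxo-2-(2-phenylethyl)cyclohexa-1,4-dien-1-yl]-1,4-benzoquinone | CC1=C(O[Si](C(C)C)(C(C)C)C(C)C)C(=O)C(CCc2ccccc2OC)=C(C2=C(CCc3ccccc3)C(=O)C(OC)=C(C)C2=O)C1=O | intermediate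
28 | 2-hydroxy-5-[4-hydroxy-5-methyl-3,6-dioxo-2-(2-phenylethyl)cyclohexa-1,4-dien-1-yl]-6-[2-(2-methoxyphenyl)ethyl]-3-methyl-1,4-benzoquinone (CNP0202346.0) | COc1ccccc1CCC1=C(C2=C(CCc3ccccc3)C(=O)C(O)=C(C)C2=O)C(=O)C(C)=C(O)C1=O | target

**Count and risks**

Total step count: 16. Longest linear sequence: 14 steps (steps 1-6, 8-11 and 13-16); steps 7 and 12 are side branches.

Steps most likely to fail:

Step 13. The aryl chromophores and the phenol being formed absorb at 254 nm and can slow the photolysis. The enone may photoisomerise. The last six-electron closure has to build a biaryl with four ortho substituents and could stall at the cyclobutenone. The fallback generates the same vinylketene without light; it sets out from 17 and returns at 25. Wolff rearrangement of 17 with PhCO2Ag and Et3N in aqueous THF (Arndt-Eistert homologation) should give (3E)-3-[2-(2-methoxyphenyl)ethyl]-4-[2,4,5-trimethoxy-3-methyl-6-(2-phenylethyl)phenyl]but-3-enoic acid F1. Oxalyl chloride with catalytic DMF converts it into the acid chloride F2. Slow addition of Et3N to F2 and 20 in toluene dehydrochlorinates F2 to vinylketene 21, which 20 traps; heating at 80-110 °C carries the material through 22, 23 and 24 to 25.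

Step 8. Addition of the alpha-branched phosphonate anion to the doubly ortho-substituted aldehyde may be slow, and the E/Z selectivity may erode. The fallback is an aldol-elimination sequence; it sets out from 9 and returns at 13. The lithium enolate (LiN(iPr)2, THF, -78 °C) of ethyl 4-(2-methoxyphenyl)butanoate F3, made by Fischer esterification of purchased 4-(2-methoxyphenyl)butanoic acid, adds to 9 to give the beta-hydroxy ester F4 as a diastereomer mixture. MsCl/Et3N gives the mesylate F5, and DBU in warm toluene eliminates methanesulfonic acid by an E1cB path to the thermodynamically preferred E ester 13.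

Step 15. The silyl vinylogous ester may be lost in the acidic aqueous medium, after which tetravalent cerium could oxidise the liberated enol by one electron; the anisole ring may also be attacked on prolonged exposure. The fallback exchanges the silyl group for an acid-stable methyl group before the oxidation; it sets out from 26 and returns at 28. Bu4NF buffered with AcOH gives the ring A hydroxyquinone F6, and Me3SiCHN2 in toluene/MeOH converts it into the ring A methoxyquinone F7. (NH4)2Ce(NO3)6 then oxidises ring B to the bis(methoxyquinone) F8, and the aqueous NaOH treatment of step 16 hydrolyses both vinylogous methyl esters to 28.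

**Further compounds**

F1 | step 13 | (3E)-3-[2-(2-methoxyphenyl)ethyl]-4-[2,4,5-trimethoxy-3-methyl-6-(2-phenylethyl)phenyl]but-3-enoic acid | OC(=O)C/C(CCc1ccccc1OC)=C/c1c(OC)c(C)c(OC)c(OC)c1CCc1ccccc1
F2 | step 13 | (3E)-3-[2-(2-methoxyphenyl)ethyl]-4-[2,4,5-trimethoxy-3-methyl-6-(2-phenylethyl)phenyl]but-3-enoyl chloride | ClC(=O)C/C(CCc1ccccc1OC)=C/c1c(OC)c(C)c(OC)c(OC)c1CCc1ccccc1
F3 | step 8 | ethyl 4-(2-methoxyphenyl)butanoate | CCOC(=O)CCCc1ccccc1OC
F4 | step 8 | ethyl 3-hydroxy-2-[2-(2-methoxyphenyl)ethyl]-3-[2,4,5-trimethoxy-3-methyl-6-(2-phenylethyl)phenyl]propanoate (racemic diastereomer mixture) | CCOC(=O)C(CCc1ccccc1OC)C(O)c1c(OC)c(C)c(OC)c(OC)c1CCc1ccccc1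
F5 | step 8 | ethyl 2-[2-(2-methoxyphenyl)ethyl]-3-(methylsulfonyloxy)-3-[2,4,5-trimethoxy-3-methyl-6-(2-phenylethyl)phenyl]propanoate (racemic diastereomer mixture) | CCOC(=O)C(CCc1ccccc1OC)C(OS(C)(=O)=O)c1c(OC)c(C)c(OC)c(OC)c1CCc1ccccc1
F6 | step 15 | 2-hydroxy-6-[2-(2-methoxyphenyl)ethyl]-3-methyl-5-[2,4,5-trimethoxy-3-methyl-6-(2-phenylethyl)phenyl]-1,4-benzoquinone | CC1=C(O)C(=O)C(CCc2ccccc2OC)=C(c2c(OC)c(C)c(OC)c(OC)c2CCc2ccccc2)C1=O
F7 | step 15 | 2-methoxy-6-[2-(2-methoxyphenyl)ethyl]-3-methyl-5-[2,4,5-trimethoxy-3-methyl-6-(2-phenylethyl)phenyl]-1,4-benzoquinone | CC1=C(OC)C(=O)C(CCc2ccccc2OC)=C(c2c(OC)c(C)c(OC)c(OC)c2CCc2ccccc2)C1=O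
F8 | step 15 | 2-methoxy-5-[4-methoxy-5-methyl-3,6-dioxo-2-(2-phenylethyl)cyclohexa-1,4-dien-1-yl]-6-[2-(2-methoxyphenyl)ethyl]-3-methyl-1,4-benzoquinone | CC1=C(OC)C(=O)C(CCc2ccccc2OC)=C(C2=C(CCc3ccccc3)C(=O)C(OC)=C(C)C2=O)C1=O
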